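The 1,2-dioxane ring is cut into the peroxy-acetal unit O1–O2–C3 (C3 = peroxy CH bearing the acetate arm) and the carbon unit C4–C5–C6 (C4 = lactone carbinol carbon, C6 = quaternary peroxy carbon). One acid-mediated [3+3] annulation joins them: the hydroperoxide oxygen O1 traps a tertiary allyl cation at C6, and the derived peroxycarbenium ion at C3 is attacked by vinylsilane carbon C4. The step exploits the 1,3-relation of nucleophilic C4 and cationic C6 across C5 and leaves a C4=C5 alkene, on which the cis-fused γ-lactone ring is closed by iodolactonisation. Precursors: an acyclic (Z)-γ-silyl tertiary allylic alcohol and methyl 3-hydroperoxy-3-methoxypropanoate.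

Key step: step 9

Remark: C1 is the lactone carbonyl, C2 its CH2, C5 the ring CH2, C7 and C8 the first two side-chain carbons; O1 is the peroxide oxygen on C6, O2 that on C3.
Assumption: 1, 6 and 13 are taken as commercially available; the future C6 carbinol centre is carried as both epimers from step 4 because it becomes a planar cation in step 9.

Step 1
Reactants: 1 (E)-5-phenylpent-4-en-1-ol; 2 1-phenyl-1H-tetrazole-5-thiol
Product: 3 1-phenyl-5-{[(4E)-5-phenylpent-4-en-1-yl]sulfanyl}-1H-tetrazole
Conditions: PPh3, DIAD, THF, 0 °C → rt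
Reagents that add atoms: none
Why: Mitsunobu reaction, in which the activated primary alcohol is displaced by the acidic tetrazolethiol (SN2 at a CH2, no stereocenter).

Step 2
Reactants: 3
Product: 5 1-phenyl-5-{[(4E)-5-phenylpent-4-en-1-yl]sulfonyl}-1H-tetrazole, via sulfoxide 4 (not isolated)
Conditions: (NH4)6Mo7O24·4H2O (10 mol %), 30% aq H2O2, EtOH, 0 °C → rt
Reagents that add atoms: hydrogen peroxide, OO
Why: Molybdate-catalysed H2O2 oxidation should take the sulfide through sulfoxide 4 to the sulfone without epoxidising the styrenyl alkene.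

Step 3
Reactants: 6 (3R)-3,7-dimethyloct-6-enoic acid [(R)-citronellic acid]
Product: 7 (4R)-4,8-dimethylnon-7-en-2-one
Conditions: MeLi (2.2 equiv), Et2O, 0 °C → rt; then cold aq NH4Cl
Reagents that add atoms: methyllithium, [Li]C
Why: Two equivalents of MeLi convert a carboxylic acid into the methyl ketone because the tetrahedral adduct persists until work-up; the stereocenter (future C8) comes from the chiral pool and is not alpha to the carbonyl, so it cannot epimerise.

Step 4
Reactants: 7
Product: 8 (4RS,6R)-4,6,10-trimethylundec-9-en-2-yn-4-ol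
Conditions: MeC≡CMgBr (1.5 equiv), THF, −20 → 0 °C; aq NH4Cl
Reagents that add atoms: prop-1-ynylmagnesium bromide, CC#C[Mg]Br
Why: 1,2-Addition of the alkynyl Grignard reagent to the methyl ketone; the new carbinol centre (future C6) forms as both epimers, which does not matter because it is ionised in step 9.

Step 5
Reactants: 8
Product: 10 (4R,6RS)-6-hydroxy-4,6-dimethylnon-7-ynal, via ozonide 9 (not isolated)
Conditions: O3, CH2Cl2, −78 °C (Sudan Red 7B end point); then PPh3, −78 °C → rt
Reagents that add atoms: ozone, [O-][O+]=O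
Why: Ozonolysis with reductive work-up; the electron-rich trisubstituted alkene should be ozonised far faster than the internal alkyne, and PPh3 reduces ozonide 9 to the aldehyde, the methyl-bearing stereocenter being remote.

Step 6
Reactants: 10; 5
Product: 11 (4RS,6R,9E,13E)-4,6-dimethyl-14-phenyltetradeca-9,13-dien-2-yn-4-ol
Conditions: 5 (1.3 equiv), KN(SiMe3)2 (1.3 equiv), DME, −60 °C; then 10, −60 °C → rt
Reagents that add atoms: none
Why: Julia–Kocienski olefination, in which the metallated sulfone adds to the unbranched aldehyde and Smiles rearrangement with loss of SO2 and the tetrazolone should give the E-alkene preferentially; the tertiary hydroxyl is too weakly acidic to quench the sulfonyl carbanion.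

Step 7
Reactants: 11
Product: 12 (2Z,4RS,6R,9E,13E)-4,6-dimethyl-14-phenyl-2-(triethylsilyl)tetradeca-2,9,13-trien-4-ol
Conditions: [Cp*Ru(MeCN)3]PF6 (2 mol %), Et3SiH (1.2 equiv), CH2Cl2, 0 °C → rt
Reagents that add atoms: triethylsilane, CC[SiH](CC)CC
Why: Ruthenium-catalysed trans-hydrosilylation of an internal propargylic alcohol delivers silicon to the alkyne carbon distal to the carbinol and hydrogen anti to it, so the Z-vinylsilane (Si cis to the carbinol carbon) should result while the isolated alkenes stay untouched.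

Step 8
Reactants: 13 dimethyl (E)-hex-3-enedioate
Product: 14 methyl 3-hydroperoxy-3-methoxypropanoate
Conditions: O3, CH2Cl2/MeOH (5:1), −78 °C; N2 purge, warm to 0 °C; rapid chromatography
Reagents that add atoms: ozone, [O-][O+]=O; methanol, CO
Why: Criegee ozonolysis in methanol, in which the symmetrical alkene gives one carbonyl oxide, trapped by MeOH as the α-methoxy hydroperoxide, and one aldehyde; the acetal carbon is racemic but becomes planar in step 9.

Step 9
Reactants: 12 (2Z,4RS,6R,9E,13E)-4,6-dimethyl-14-phenyl-2-(triethylsilyl)tetradeca-2,9,13-trien-4-ol; 14 methyl 3-hydroperoxy-3-methoxypropanoate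
Product: 16 methyl 2-[(3S,6R)-4,6-dimethyl-6-[(2R,5E,9E)-2-methyl-10-phenyldeca-5,9-dien-1-yl]-3,6-dihydro-1,2-dioxin-3-yl]acetate, via allylic peroxy acetal 15 (not isolated)
Conditions: 14 (2 equiv), chiral imidodiphosphorimidate acid (S,S)-HN[P(=NSO2CF3)(O2Ar*)]2 (Ar*(OH)2 = (S)-3,3′-bis[3,5-bis(trifluoromethyl)phenyl]-1,1′-bi-2-naphthol; 5 mol %), 5 Å molecular sieves, CH2Cl2, −60 → −30 °C; aq NaHCO3
Reagents that add atoms: none
Why: Proposed new method: the confined chiral acid ionises the tertiary allylic alcohol of 12 to a tertiary allyl cation that the hydroperoxide oxygen of 14 traps at C6 (O1–C6, giving 15), then ionises the methoxy acetal of 15 to a peroxycarbenium ion at C3 that is attacked ipso by the silicon-bearing alkene carbon C4 (C3–C4), and the β-silyl cation at C5 sheds the Et3Si group to leave the C4=C5 alkene and regenerate the acid. The closest known reaction types are the silyl-Prins (vinylsilane-terminated oxocarbenium) cyclisation and Lewis-acid C–C bond formation at peroxycarbenium ions generated from monoperoxy acetals, neither shown for this combination. The 3,6-dihydro-1,2-dioxine ring closes 6-endo-trig with both alkene carbons in the ring, the β-silicon effect directing attack through C4 and not 5-exo through C5. C3 is meant to be set by the chiral counter-anion in the peroxycarbenium ion pair (catalyst control, as in confined-acid asymmetric Prins cyclisations; the antipode giving 3S must be confirmed on a model), whereas C6 arises from a planar cation without bias, so the 6-epimer is expected alongside and is removed by chromatography. The step needs chemoselective ionisation of the tertiary allylic C–O bond beside two 1,2-disubstituted alkenes (secured by the stability of the tertiary allyl cation), capture at C6 and not at the silyl-bearing terminus C4, and the Z geometry at C4=C5 from step 7 so that C3 and C6 can join the same ring.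

Step 10
Reactants: 16
Product: 17 (3R,4S,4aR,7aS)-4-iodo-3,4a-dimethyl-3-[(2R,5E,9E)-2-methyl-10-phenyldeca-5,9-dien-1-yl]tetrahydro-3H-furo[3,2-c][1,2]dioxin-6(4H)-one
Conditions: I2 (3 equiv), MeCN, 0 °C → rt, dark; aq Na2S2O3
Reagents that add atoms: iodine, II
Why: Iodolactonisation of a γ,δ-unsaturated ester, in which the iodonium ion on C4=C5 is opened anti by the ester carbonyl oxygen at the tertiary carbon C4 (5-exo) and iodide removes the methyl group; the acetate arm on C3 reaches C4 only on its own face, so the lactone is cis-fused, which sets C4, and iodine sits trans on C5 as a temporary stereocenter.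

Step 11
Reactants: 17
Product: 18 (3R,4aS,7aS)-3,4a-dimethyl-3-[(2R,5E,9E)-2-methyl-10-phenyldeca-5,9-dien-1-yl]tetrahydro-3H-furo[3,2-c][1,2]dioxin-6(4H)-one
Conditions: Bu3SnH (2 equiv, 0.5 M), Et3B (0.2 equiv)/air, toluene, 0 °C → rt
Reagents that add atoms: none
Why: Tin hydride radical-chain deiodination replaces iodine at C5 by hydrogen and erases that temporary stereocenter; at high stannane concentration hydrogen transfer to the C5 radical should outrun its attack on the neighbouring O–O bond, and cold initiation by Et3B/air spares the peroxide.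

Compound list
1 | (E)-5-phenylpent-4-en-1-ol | OCCC/C=C/c1ccccc1 | starting material
2 | 1-phenyl-1H-tetrazole-5-thiol | Sc1nnnn1-c1ccccc1 | starting material
3 | 1-phenyl-5-{[(4E)-5-phenylpent-4-en-1-yl]sulfanyl}-1H-tetrazole | S(CCC/C=C/c1ccccc1)c1nnnn1-c1ccccc1 | intermediate
4 | 1-phenyl-5-{[(4E)-5-phenylpent-4-en-1-yl]sulfinyl}-1H-tetrazole (sulfoxide, not isolated) | O=S(CCC/C=C/c1ccccc1)c1nnnn1-c1ccccc1 | intermediate
5 | 1-phenyl-5-{[(4E)-5-phenylpent-4-en-1-yl]sulfonyl}-1H-tetrazole | O=S(=O)(CCC/C=C/c1ccccc1)c1nnnn1-c1ccccc1 | intermediate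
6 | (3R)-3,7-dimethyloct-6-enoic acid | C[C@@H](CC(=O)O)CCC=C(C)C | starting material
7 | (4R)-4,8-dimethylnon-7-en-2-one | CC(=O)C[C@H](C)CCC=C(C)C | intermediate
8 | (4RS,6R)-4,6,10-trimethylundec-9-en-2-yn-4-ol | CC#CC(C)(O)C[C@H](C)CCC=C(C)C | intermediate
9 | (4RS,6R)-8-(5,5-dimethyl-1,2,4-trioxolan-3-yl)-4,6-dimethyloct-2-yn-4-ol (ozonide, not isolated) | CC#CC(C)(O)C[C@H](C)CCC1OOC(C)(C)O1 | intermediate
10 | (4R,6RS)-6-hydroxy-4,6-dimethylnon-7-ynal | CC#CC(C)(O)C[C@H](C)CCC=O | intermediate
11 | (4RS,6R,9E,13E)-4,6-dimethyl-14-phenyltetradeca-9,13-dien-2-yn-4-ol | CC#CC(C)(O)C[C@H](C)CC/C=C/CC/C=C/c1ccccc1 | intermediate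
12 | (2Z,4RS,6R,9E,13E)-4,6-dimethyl-14-phenyl-2-(triethylsilyl)tetradeca-2,9,13-trien-4-ol | C/C([Si](CC)(CC)CC)=C/C(C)(O)C[C@H](C)CC/C=C/CC/C=C/c1ccccc1 | intermediate
13 | dimethyl (E)-hex-3-enedioate | COC(=O)C/C=C/CC(=O)OC | starting material
14 | methyl 3-hydroperoxy-3-methoxypropanoate | COC(=O)CC(OC)OO | intermediate
15 | methyl 3-methoxy-3-{[(2Z,4RS,6R,9E,13E)-4,6-dimethyl-14-phenyl-2-(triethylsilyl)tetradeca-2,9,13-trien-4-yl]peroxy}propanoate (allylic peroxy acetal, not isolated) | COC(=O)CC(OC)OOC(C)(C[C@H](C)CC/C=C/CC/C=C/c1ccccc1)/C=C(/C)[Si](CC)(CC)CC | intermediate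
16 | methyl 2-[(3S,6R)-4,6-dimethyl-6-[(2R,5E,9E)-2-methyl-10-phenyldeca-5,9-dien-1-yl]-3,6-dihydro-1,2-dioxin-3-yl]acetate | C[C@H](CC/C=C/CC/C=C/c1ccccc1)C[C@]1(C)C=C(C)[C@H](CC(=O)OC)OO1 | intermediate
17 | (3R,4S,4aR,7aS)-4-iodo-3,4a-dimethyl-3-[(2R,5E,9E)-2-methyl-10-phenyldeca-5,9-dien-1-yl]tetrahydro-3H-furo[3,2-c][1,2]dioxin-6(4H)-one | C[C@H](CC/C=C/CC/C=C/c1ccccc1)C[C@]1(C)[C@@H](I)[C@]2(C)OC(=O)C[C@@H]2OO1 | intermediate
18 | (3R,4aS,7aS)-3,4a-dimethyl-3-[(2R,5E,9E)-2-methyl-10-phenyldeca-5,9-dien-1-yl]tetrahydro-3H-furo[3,2-c][1,2]dioxin-6(4H)-one | C[C@H](CC/C=C/CC/C=C/c1ccccc1)C[C@]1(C)C[C@]2(C)OC(=O)C[C@@H]2OO1 | target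

Total step count: 11. Longest linear sequence: 8 steps (3, 4, 5, 6, 7, 9, 10, 11, from 6).

Steps most likely to fail

1. Step 9 (the step carrying the label "Proposed new method:"). The tertiary allyl cation may lose a proton to a diene or the vinylsilane may be protodesilylated before C–O capture. The peroxy acetal may fragment heterolytically at the O–O bond. Facial discrimination by the counter-anion at C3 may be low, and there is none at C6, so up to four diastereomers could result. Fallback with known reactions, setting out from 12 and coming back at 16: iododesilylation of 12 with N-iodosuccinimide in MeCN (retention) should give (2Z,4RS,6R,9E,13E)-2-iodo-4,6-dimethyl-14-phenyltetradeca-2,9,13-trien-4-ol F1. Heck coupling with methyl acrylate (Pd(OAc)2, Ag2CO3, DMF) should give methyl (2E,4Z,6RS,8R,11E,15E)-6-hydroxy-4,6,8-trimethyl-16-phenylhexadeca-2,4,11,15-tetraenoate F2. Acid-catalysed exchange of the tertiary allylic hydroxyl with H2O2 (50% H2O2, catalytic H2SO4, Et2O, 0 °C) should give methyl (2E,4Z,6RS,8R,11E,15E)-6-hydroperoxy-4,6,8-trimethyl-16-phenylhexadeca-2,4,11,15-tetraenoate F3. Amine-mediated intramolecular conjugate addition of the hydroperoxide (Et2NH, CF3CH2OH) then closes the O2–C3 bond 6-exo and returns to 16. This path forms the ring by two C–O bonds and gives 16 as a C3/C6 diastereomer mixture to be separated.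

2. Step 10. Removal of the methyl group from the alkoxy-lactonium intermediate may be slow, so that the iodonium ion reverts while iodine adds reversibly to the side-chain alkenes, and liberated iodide may begin to reduce the O–O bond. Fallback setting out from 16 and coming back at 17: hydrolysis with pig liver esterase (pH 7 phosphate buffer/acetone) should give 2-[(3S,6R)-4,6-dimethyl-6-[(2R,5E,9E)-2-methyl-10-phenyldeca-5,9-dien-1-yl]-3,6-dihydro-1,2-dioxin-3-yl]acetic acid F4. Its carboxylate is then cyclised under kinetic iodolactonisation conditions (I2, NaHCO3, MeCN/H2O, 0 °C) to 17.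

3. Step 7. Silicon may be delivered to the wrong alkyne carbon, or turnover may stall at the congested tertiary propargylic alcohol. Fallback setting out from 11 and coming back at 16: silylation with 1,1,3,3-tetramethyldisilazane should give {[(4RS,6R,9E,13E)-4,6-dimethyl-14-phenyltetradeca-9,13-dien-2-yn-4-yl]oxy}dimethylsilane F5. KOtBu-catalysed intramolecular anti-hydrosilylation should give (5RS)-2,2,3,5-tetramethyl-5-[(2R,5E,9E)-2-methyl-10-phenyldeca-5,9-dien-1-yl]-2,5-dihydro-1,2-oxasilole F6, in which the ring enforces the Z geometry. MeLi opens the Si–O bond to (2Z,4RS,6R,9E,13E)-4,6-dimethyl-14-phenyl-2-(trimethylsilyl)tetradeca-2,9,13-trien-4-ol F7, which is taken through the conditions of step 9 in place of 12 and rejoins the route at 16.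

Further compounds
F1 | step 9 | (2Z,4RS,6R,9E,13E)-2-iodo-4,6-dimethyl-14-phenyltetradeca-2,9,13-trien-4-ol | C/C(I)=C/C(C)(O)C[C@H](C)CC/C=C/CC/C=C/c1ccccc1
F2 | step 9 | methyl (2E,4Z,6RS,8R,11E,15E)-6-hydroxy-4,6,8-trimethyl-16-phenylhexadeca-2,4,11,15-tetraenoate | COC(=O)\C=C\C(\C)=C/C(C)(O)C[C@H](C)CC/C=C/CC/C=C/c1ccccc1
F3 | step 9 | methyl (2E,4Z,6RS,8R,11E,15E)-6-hydroperoxy-4,6,8-trimethyl-16-phenylhexadeca-2,4,11,15-tetraenoate | COC(=O)\C=C\C(\C)=C/C(C)(OO)C[C@H](C)CC/C=C/CC/C=C/c1ccccc1
F4 | step 10 | 2-[(3S,6R)-4,6-dimethyl-6-[(2R,5E,9E)-2-methyl-10-phenyldeca-5,9-dien-1-yl]-3,6-dihydro-1,2-dioxin-3-yl]acetic acid | C[C@H](CC/C=C/CC/C=C/c1ccccc1)C[C@]1(C)C=C(C)[C@H](CC(=O)O)OO1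
F5 | step 7 | {[(4RS,6R,9E,13E)-4,6-dimethyl-14-phenyltetradeca-9,13-dien-2-yn-4-yl]oxy}dimethylsilane | CC#CC(C)(O[SiH](C)C)C[C@H](C)CC/C=C/CC/C=C/c1ccccc1
F6 | step 7 | (5RS)-2,2,3,5-tetramethyl-5-[(2R,5E,9E)-2-methyl-10-phenyldeca-5,9-dien-1-yl]-2,5-dihydro-1,2-oxasilole | CC1=CC(C)(C[C@H](C)CC/C=C/CC/C=C/c2ccccc2)O[Si]1(C)C
F7 | step 7 | (2Z,4RS,6R,9E,13E)-4,6-dimethyl-14-phenyl-2-(trimethylsilyl)tetradeca-2,9,13-trien-4-ol | C/C([Si](C)(C)C)=C/C(C)(O)C[C@H](C)CC/C=C/CC/C=C/c1ccccc1
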